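Its constants are assumed; what happens was integrated by code.

We are about to run this flask beside a neighbour with 42 mM of solid substrate, and for both we want the target standing at the end.

    gas phase ⇌ dissolved gas, rate k1*(csat - [dissolved gas]) (k1 = 0.71 min⁻¹, csat = 6.2 mM)
    dissolved gas ⇌ dormant form (K2 = 9.0, k2 = 0.032 min⁻¹)
    solid substrate ⇌ starting material, rate k3*(cs3 - [starting material]) while solid is left; crystals form when [starting material] > cs3 (cs3 = 5.9 mM, k3 = 0.047 min⁻¹)
    starting material + dissolved gas + catalyst → catalyst + target (k4 = 22000 M⁻² min⁻¹)
    target + catalyst ⇌ isomer of the product + catalyst, rate k5*[catalyst]*[target] forward; the back reaction follows from the equilibrium constant (K5 = 22, k5 = 77 M⁻¹ min⁻¹)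

solid substrate 25 mM; gas phase 6.2 mM (held); catalyst 2.5 mol%; time 50 min

- given per volume of solution although it is solid: solid substrate
- at the start none of the gas is dissolved
- at the start none of the solid substrate is in solution
- run time (flask): 50 min

1. the target standing at 50 min, as a percentage of the solid substrate charged
2. the change that raises the amount of target at 50 min, in percent of the solid substrate charged most ("none" if none brings more than 2 percentage points) (spring / noon / autumn / dawn / none)
3. amount of target at 50 min, in percent of the solid substrate charged, after dawn

- spring: doubling the solubility in step 3, all else as stated
- noon: doubling the dissolution coefficient of step 3, all else as stated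
- autumn: doubling the saturation concentration of gas phase, all else as stated
- dawn: doubling the transfer coefficient of step 1, all else as stated

We turn the constants into times at the charged amounts, adding one process at a time. First the main step: with gas at saturation and catalyst at 0.625 mM, starting material is consumed pseudo-first-order with a capture constant of 0.0853 min⁻¹, a time of 11.7 min. On a solution held at the solubility, that gives 101% of the charge in 50 min.

Now we add dissolution. Its time of 21.3 min is longer than the capture time. Inflow and capture balance at 2.10 mM, or 8.39% of the charge: the dissolution coefficient times the solubility, over the sum of that coefficient and the capture constant, which we call the standing level. The flow through it is 0.179 mM min⁻¹, reached after about 7.56 min, so the product falls to 30.3% of the charge.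

Then we add isomerisation. The half-life of target by its forward rate is 14 min, shorter than the run, so our figure for target drops to 12.9%. We leave out two corrections: a gas deficit of about 0.531 mM below saturation, and the return of isomer, whose equilibrium constant is 22.

The flow formula ranks the changes. Spring multiplies the flow by 2, noon by 1.48 and autumn by 1.22, while dawn acts on the gas deficit. We choose spring.

The forecast gives 12.7%, against our 12.9%, with spring as the best change and 12.9% after dawn, holding that “gas transfer is already close to saturation”.

The flask gives 12.7%, spring gains 12 percentage points, and dawn gives 12.9%. Dawn's gain is 0.22 points, with dissolved gas at 5.74 mM in this flask. The standing level of 8.39%, reckoned at saturation, meets 8.80% of starting material in this flask at 50.0 min. In the neighbour with 42 mM, the catalyst rises with the charge, so the same formula gives 3.47% of its charge, and that neighbour holds 3.70% of starting material and 6.29% of target.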